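## Structural features

The target joins a 7-methoxycoumarin (benzene ring A fused to pyran-2-one ring C) through coumarin C-3 to C-1 of a six-membered carbocycle, ring B. Ring B is a 2-aryl-cyclohex-2-ene-1,4-dione: C-1=C-2 is the alkene, C-3 and C-6 are ketones, C-5 is a CH2 group, and C-4 is a fully substituted carbinol carrying the hydroxyl and a 3-methylbut-2-enyl (prenyl) chain. C-4, of (R) configuration, is the only stereocentre, so no neighbouring centre can relay its configuration and it must be set by a reagent or catalyst. Ring B is formally the hydrate of a 2-aryl-5-prenyl-1,4-benzoquinone: the C-4 hydroxyl is β to the C-6 ketone, so enolisation at C-5 can expel it or open the ring by retro-aldol cleavage, and it is also a tertiary α-ketol with respect to C-3. Other sensitive sites are the enedione and the coumarin C-3=C-4 bond (both conjugate acceptors), the lactone (hydroxide, hard nucleophiles) and the trisubstituted prenyl alkene (electrophilic halogen, strong acid, oxidants). The real difficulty is to create the quaternary carbinol enantioselectively and then to close and carry a dehydration-prone ring under near-neutral conditions. The feature exploited is that C-4 is the carbinol carbon of the β-hydroxy ketone C-4/C-5/C-6 and also has the C-3 carbonyl directly attached. Cutting C-4–C-5 therefore gives an acceptor whose two adjacent carbonyl oxygens can bind one metal, and a donor in which C-5 is the only nucleophilic carbon.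

## Logic of the disconnections

**16 from 15.** Only the O–Si bond on the C-4 oxygen is added in the backward direction. In 16 the free hydroxyl is β to C-6 and γ to C-1, so earlier steps would face retro-aldol cleavage, hemiketal formation or loss of water. No skeletal simplification results, but every earlier step gains tolerance. The forward step must remove silicon without base and without strong acid.

**15 from 13 (through 14).** The C-1=C-2 double bond is cut as an aldol-condensation retron, so that C-2 becomes the methyl group of the C-3 ketone and C-1 an aryl ketone. Ring B is opened to an acyclic chain that carries only carbonyl functionality. The forward step requires C-2, not C-5, to be the nucleophile and C-1, not C-6, to be attacked. The first is helped by mild buffering and the silyl ether. The second follows from ring-closure stereoelectronics: the six-membered enolendo closure is allowed, the five-membered enolendo closure onto C-6 is disfavoured.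

**13 from 12.** The C-2–C-3 bond is cut, turning the methyl ketone into a thioester. C-3 is then at the carboxylic oxidation level, which the next cut needs, and a thioester is the acyl derivative that a palladium/organozinc couple converts into a ketone beside ketones, a lactone and a silyl ether. The gain is one carbon less and a handle that distinguishes C-3 from C-1 and C-6. The demand is methyl transfer to a fully substituted thioester in the presence of a 1,2-diketone. The C-4 descriptor stays (R) because the thioester carbon, like the later ketone carbon, ranks second.

**12 from 6 and 11.** The C-4–C-5 bond, the aldol bond of the β-oxy ketone, is cut. It is the strategic cut for three reasons: it divides the molecule into two halves of similar size, it is the one bond whose formation creates the stereocentre, and it leaves in 11 a ketone (C-4) flanked by the thioester carbonyl (C-3) for two-point binding to chiral divalent copper. 6 has a single nucleophilic carbon. As a design point, 6 carries a triethylsilyl group in place of a smaller trialkylsilyl group. The enol ether then survives purification, and silyl transfer in the aldol leaves the C-4 oxygen protected by a group that lasts through the next two steps. The free carbinol, which would equilibrate with a five-membered hemiketal on C-1 and could cleave by retro-aldol, is never released before the end, and a separate protection step is saved. The demands are face selectivity at the ketone, ketone-over-thioester selectivity and catalyst turnover.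

**6 from 5, 4, and 1 plus 2.** The enol O–Si bond of 6 is cut to give 5. The C-6 carbonyl oxygen of 5 is removed to give 4 (oxidation of the CH2 between ketone and methyl). 4 is cut at the coumarin C-3=C-4 bond and the lactone C–O bond to give 1 and 2. A 3-acylcoumarin is the direct condensation product of a salicylaldehyde and a β-keto ester, and its acyl chain already holds C-1, C-6 and C-5. The oxidation must stop at the diketone; silylation can occur only towards the methyl group.

**11 from 10, 8 plus 9, and 7.** The C-4 carbonyl is masked as a dithiane in 10. The bond from the dithiane carbon to the first prenyl carbon is cut to give 8 and 9, and the acyl C–S bond of 8 is traced to 7. The dithiane carbon is an acyl-anion equivalent made acidic by the carboxyl group, so the prenyl group enters by alkylation at its primary carbon. The ester-to-thioester exchange is placed at the unhindered stage. The unmasking must spare the prenyl alkene, the thioester and the base-sensitive β,γ-unsaturated ketone.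

## Other disconnections considered

**Alternative 1:** The cut is the C-2–C-3 bond of ring B. The precursor would be the Z enol triflate aldehyde [(1Z,5R)-5-formyl-2-(7-methoxy-2-oxochromen-3-yl)-8-methyl-3-oxo-5-(triethylsilyloxy)nona-1,7-dien-1-yl] trifluoromethanesulfonate A2, in which C-4 already carries its silyloxy and prenyl groups. CrCl2 (divalent chromium) with catalytic NiCl2 would convert the C-2 triflate, by oxidative addition to zerovalent nickel and transfer to chromium, into an alkenylchromium species. This adds to the C-3 aldehyde and closes ring B as 3-[3-hydroxy-4-(3-methylbut-2-enyl)-6-oxo-4-(triethylsilyloxy)cyclohex-1-enyl]-7-methoxycoumarin A1, a C-3 epimer mixture that later oxidation would converge.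
- In its favour: organochromium reagents add to aldehydes beside ketones and lactones, the hindered aldehyde is no obstacle, and no enolate is involved, so the C-4 oxygen cannot be lost through C-5 enolisation during closure. In reliability and chemoselectivity of the ring closure this alternative is the better one.
- Against it: the cut does not create the C-4 stereocentre, which would need a separate asymmetric step of the kind used in the chosen plan. A2 is a vinylogous acyl triflate that must be made as one geometric isomer and is open to addition–elimination. A2 still contains a β-silyloxy ketone. Several equivalents of a toxic chromium salt are needed. A1 is two steps (oxidation, desilylation) from the target.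
- Comparison: structurally the chosen plan joins the two halves and sets the stereocentre in one step, whereas this one forms only a ring bond. Mechanistically the alkenylchromium addition is more chemoselective than an aldol condensation but carries no stereochemical information. In step economy it is longer before the key step and about equal after it.

**Alternative 2:** The cut is the bond between the first and second carbon of the prenyl chain. The cuprate from 2-methylprop-1-enylmagnesium bromide and CuI would open the enantiopure epoxide methyl 2-[(2R)-2-(hydroxymethyl)oxiran-2-yl]acetate A4 at its ring CH2. This gives methyl (3R)-3-hydroxy-3-(hydroxymethyl)-6-methylhept-5-enoate A3, with the tertiary hydroxyl released and the stereocentre untouched.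
- In its favour: substitution at the unhindered CH2 of a 2,2-disubstituted epoxide by an alkenyl cuprate is dependable, the stereocentre takes no part in the bond formation, and its configuration would rest on a well-understood asymmetric epoxidation. In certainty of absolute configuration this alternative is at least the equal of the chosen plan and probably the better.
- Against it: the key step builds only a small acyclic fragment without ring B or the coumarin. The hydroxymethyl group (future C-3), the ester (future C-6), C-1 and C-2 must then be elaborated in a long linear sequence with repeated redox and protecting-group changes. Under the basic cuprate conditions the primary alkoxide can shift the epoxide (Payne rearrangement), and the ester enolate can open the epoxide by β-elimination.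
- Comparison: structurally the stereocentre is made early on a small piece, whereas the chosen plan makes it at the point of convergence. Mechanistically it is more predictable than a chelation-controlled catalytic aldol on a new substrate pair. In step economy it loses clearly.

**Alternative 3:** The cut is the C-3–C-4 bond of ring B. The precursor would be the Z enal ketone (2Z)-4-(tert-butyldimethylsilyloxy)-3-(7-methoxy-2-oxochromen-3-yl)-9-methyl-6-oxodeca-2,8-dienal A6. A chiral triazolium-derived N-heterocyclic carbene would add to the aldehyde, and the Breslow intermediate would attack the prenyl ketone. Release of the carbene would give 3-[6-(tert-butyldimethylsilyloxy)-4-hydroxy-4-(3-methylbut-2-enyl)-3-oxocyclohex-1-enyl]-7-methoxycoumarin A5, with ring B closed and C-4 set.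
- In its favour: ring and stereocentre form in one metal-free, redox-neutral, atom-economic step, C-3 arrives directly as the ketone, and aldehyde–ketone benzoin closures to six-membered tertiary α-ketols are an established reaction type. In coupling ring closure with stereocentre formation it is better than the chosen plan, which needs a separate closure.
- Against it: with an enal the carbene adduct can divert to homoenolate or acyl azolium pathways. The ketone of A6 is flanked by two CH2 groups of similar size, so face discrimination rests on remote differences, whereas the chosen acceptor sets a chelating thioester against a CH2. The base that generates the carbene can move the β,γ double bond into conjugation, isomerise the Z enal and eliminate the silyloxy group β to the ketone. A6 has a second stereocentre at C-6, and A5 still needs desilylation and oxidation there.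
- Comparison: structurally elegant with a short end-game in principle, mechanistically less secure in chemoselectivity and face selectivity for this substrate, and about equal in overall step count once A6 with defined alkene geometry is included.

Key step: step 7

Assumption: the sense of induction established for bis(oxazoline)-copper complexes with chelated α-keto esters is taken to hold for the α-keto thioester 11, so the (R,R) ligand is specified; the (S,S) ligand would be used if the sense proved opposite.

## Route

Step 1
Reactants: 1 2-hydroxy-4-methoxybenzaldehyde; 2 ethyl 3-oxopentanoate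
Product: 4 7-methoxy-3-propanoylcoumarin, via Knoevenagel adduct 3 (not isolated)
Conditions: piperidine (cat.), EtOH, reflux
Reagents that add atoms: none
Why: Knoevenagel condensation of the β-keto ester with the aldehyde gives 3, whose phenol then attacks the ethyl ester (intramolecular transesterification) to close the pyranone; reversible amine addition equilibrates the alkene geometry. This is the standard entry to 3-acylcoumarins.

Step 2
Reactants: 4 7-methoxy-3-propanoylcoumarin
Product: 5 1-(7-methoxy-2-oxochromen-3-yl)propane-1,2-dione
Conditions: SeO2 (1.1 equiv), 1,4-dioxane/H2O, 90 °C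
Reagents that add atoms: selenium dioxide, O=[Se]=O
Why: Riley oxidation: SeO2 oxidises the only enolisable position, the CH2 next to the ketone, to a carbonyl group. The reagent is kept near one equivalent to spare the new acetyl group.

Step 3
Reactants: 5 1-(7-methoxy-2-oxochromen-3-yl)propane-1,2-dione
Product: 6 7-methoxy-3-[2-(triethylsilyloxy)prop-2-enoyl]coumarin
Conditions: TESOTf, Et3N, CH2Cl2, −78 to 0 °C
Reagents that add atoms: triethylsilyl trifluoromethanesulfonate, CC[Si](CC)(CC)OS(=O)(=O)C(F)(F)F
Why: Soft enolisation of a 1,2-diketone with a silyl triflate and an amine; only the acetyl carbonyl has α-hydrogens, so a single 2-silyloxyenone can form. The triethylsilyl enol ether should survive rapid chromatography on deactivated silica.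

Step 4
Reactants: 7 ethyl 1,3-dithiane-2-carboxylate
Product: 8 S-ethyl 1,3-dithiane-2-carbothioate
Conditions: AlMe3, EtSH, CH2Cl2, 0 °C to rt; dilute HCl work-up
Reagents that add atoms: ethanethiol, CCS
Why: Aluminium-mediated ester-to-thioester exchange: dimethylaluminium ethanethiolate, formed from AlMe3 and the thiol, delivers thiolate to the ester carbonyl. The ester is still unhindered at this stage.

Step 5
Reactants: 8 S-ethyl 1,3-dithiane-2-carbothioate; 9 prenyl bromide (1-bromo-3-methylbut-2-ene)
Product: 10 S-ethyl 2-(3-methylbut-2-enyl)-1,3-dithiane-2-carbothioate
Conditions: LiN(SiMe3)2, THF, −78 °C; then 9, −78 to 0 °C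
Reagents that add atoms: none
Why: Alkylation of a thioester enolate stabilised by two sulfur atoms with a reactive allylic bromide; the soft, hindered carbanion attacks the primary carbon (SN2), giving the linear prenyl group. Low temperature suppresses loss of thiolate from the enolate.

Step 6
Reactants: 10 S-ethyl 2-(3-methylbut-2-enyl)-1,3-dithiane-2-carbothioate
Product: 11 S-ethyl 5-methyl-2-oxohex-4-enethioate
Conditions: PhI(OCOCF3)2, MeCN/H2O (9:1), 0 °C, short reaction time
Reagents that add atoms: water, O
Why: Oxidative dethioacetalisation with a trivalent iodine reagent: sulfur is activated, water adds and the ketone is released within minutes. The short, base-free treatment should spare the prenyl alkene, the thioester and the β,γ-unsaturated ketone; 11 is dried and used at once.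

Step 7
Reactants: 6 7-methoxy-3-[2-(triethylsilyloxy)prop-2-enoyl]coumarin; 11 S-ethyl 5-methyl-2-oxohex-4-enethioate
Product: 12 S-ethyl (2R)-5-(7-methoxy-2-oxochromen-3-yl)-2-(3-methylbut-2-enyl)-4,5-dioxo-2-(triethylsilyloxy)pentanethioate
Conditions: Cu(OTf)2 (10 mol%), (R,R)-tBu-box (11 mol%), THF, −78 to −40 °C, slow addition of 6 to excess 11; filtration through silica, no aqueous acid
Reagents that add atoms: none
Why: This is a catalytic asymmetric Mukaiyama aldol addition; the closest known reaction type is the addition of enolsilanes to pyruvate-type α-keto esters catalysed by copper bis(oxazoline) triflate complexes. The divalent copper centre, carrying (R,R)-2,2'-isopropylidenebis(4-tert-butyl-2-oxazoline), binds 11 through the ketone oxygen and the thioester carbonyl oxygen in a five-membered, distorted square-planar chelate that activates the ketone. One tert-butyl group of the ligand covers one face of the bound ketone, and the terminal CH2 of 6 attacks the open face through an open transition state, forming the C-4 to C-5 bond. Transfer of the triethylsilyl group from the oxocarbenium oxygen to the copper alkoxide releases 12 as its silyl ether and frees the catalyst; no ring is closed. The new stereocentre C-4 is set by the catalyst alone: attack on the re face of the ketone gives the (R) carbinol, and because the (S,S) ligand is known to expose the si face of chelated α-keto esters, the (R,R) ligand is chosen. Ketone-over-thioester selectivity follows from the higher electrophilicity of the ketone within the chelate, and site selectivity in the donor from its single nucleophilic carbon. Coumarin C-4 is a weak competing acceptor because the 7-methoxy group makes it a vinylogous ester. Excess 11 and slow addition of 6 are planned so that the 1,2-diketone of the product does not act as a second acceptor.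

Step 8
Reactants: 12 S-ethyl (2R)-5-(7-methoxy-2-oxochromen-3-yl)-2-(3-methylbut-2-enyl)-4,5-dioxo-2-(triethylsilyloxy)pentanethioate
Product: 13 (4R)-1-(7-methoxy-2-oxochromen-3-yl)-4-(3-methylbut-2-enyl)-4-(triethylsilyloxy)hexane-1,2,5-trione
Conditions: MeZnI (3 equiv), PdCl2(PPh3)2 (10 mol%), toluene/THF, rt
Reagents that add atoms: methylzinc iodide, C[Zn]I
Why: Fukuyama coupling: zerovalent palladium, formed from PdCl2(PPh3)2 and the organozinc, inserts into the acyl C–S bond, methyl passes from zinc to palladium and reductive elimination gives the methyl ketone. Alkylzinc iodides do not add to ketones or the lactone at room temperature, and the silyl ether blocks retro-aldol cleavage; C-4 is not involved.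

Step 9
Reactants: 13 (4R)-1-(7-methoxy-2-oxochromen-3-yl)-4-(3-methylbut-2-enyl)-4-(triethylsilyloxy)hexane-1,2,5-trione
Product: 15 7-methoxy-3-[(4R)-4-(3-methylbut-2-enyl)-3,6-dioxo-4-(triethylsilyloxy)cyclohex-1-enyl]coumarin, via ring B ketol 14 (not isolated)
Conditions: pyrrolidine (0.3 equiv), AcOH (0.6 equiv), toluene, 4 Å MS, rt to 40 °C
Reagents that add atoms: none
Why: Intramolecular aldol condensation (the ring-closing half of a Robinson annulation) under amine–acid buffering: the C-2 methyl group of the C-3 ketone adds to the C-1 ketone in a 6-(enolendo)-exo-trig closure, whereas attack on C-6 would be a disfavoured 5-(enolendo)-exo-trig closure. Loss of water from tertiary ketol 14 gives the aryl-conjugated enedione. The weakly acidic buffer and the silyl ether are chosen so that enolisation at C-5 does not expel the C-4 oxygen; C-4 itself is untouched.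

Step 10
Reactants: 15 7-methoxy-3-[(4R)-4-(3-methylbut-2-enyl)-3,6-dioxo-4-(triethylsilyloxy)cyclohex-1-enyl]coumarin
Product: 16 7-methoxy-3-[(4R)-4-hydroxy-4-(3-methylbut-2-enyl)-3,6-dioxocyclohex-1-enyl]coumarin (CNP0250763.1)
Conditions: HF·pyridine, pyridine, THF, 0 °C to rt
Reagents that add atoms: none
Why: Fluoride cleavage of the tertiary triethylsilyl ether under pyridine buffering. The medium is neither basic enough to enolise C-5 nor acidic enough to ionise C-4, so dehydration to the quinone and retro-aldol opening should be avoided and the C-4 configuration is retained.

## Compound list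

1 | 2-hydroxy-4-methoxybenzaldehyde | COc1ccc(C=O)c(O)c1 | starting material
2 | ethyl 3-oxopentanoate | CCC(=O)CC(=O)OCC | starting material
3 | ethyl 2-[(2-hydroxy-4-methoxyphenyl)methylidene]-3-oxopentanoate (Knoevenagel adduct, formed in the flask, alkene geometry not fixed) | CCOC(=O)C(=Cc1ccc(OC)cc1O)C(=O)CC | intermediate
4 | 7-methoxy-3-propanoylcoumarin | CCC(=O)c1cc2ccc(OC)cc2oc1=O | intermediate
5 | 1-(7-methoxy-2-oxochromen-3-yl)propane-1,2-dione | CC(=O)C(=O)c1cc2ccc(OC)cc2oc1=O | intermediate
6 | 7-methoxy-3-[2-(triethylsilyloxy)prop-2-enoyl]coumarin (fragment 1) | C=C(O[Si](CC)(CC)CC)C(=O)c1cc2ccc(OC)cc2oc1=O | intermediate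
7 | ethyl 1,3-dithiane-2-carboxylate | CCOC(=O)C1SCCCS1 | starting material
8 | S-ethyl 1,3-dithiane-2-carbothioate | CCSC(=O)C1SCCCS1 | intermediate
9 | prenyl bromide (1-bromo-3-methylbut-2-ene) | CC(C)=CCBr | starting material
10 | S-ethyl 2-(3-methylbut-2-enyl)-1,3-dithiane-2-carbothioate | CCSC(=O)C1(CC=C(C)C)SCCCS1 | intermediate
11 | S-ethyl 5-methyl-2-oxohex-4-enethioate (fragment 2) | CCSC(=O)C(=O)CC=C(C)C | intermediate
12 | S-ethyl (2R)-5-(7-methoxy-2-oxochromen-3-yl)-2-(3-methylbut-2-enyl)-4,5-dioxo-2-(triethylsilyloxy)pentanethioate | CCSC(=O)[C@@](O[Si](CC)(CC)CC)(CC=C(C)C)CC(=O)C(=O)c1cc2ccc(OC)cc2oc1=O | intermediate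
13 | (4R)-1-(7-methoxy-2-oxochromen-3-yl)-4-(3-methylbut-2-enyl)-4-(triethylsilyloxy)hexane-1,2,5-trione | CC(=O)[C@@](O[Si](CC)(CC)CC)(CC=C(C)C)CC(=O)C(=O)c1cc2ccc(OC)cc2oc1=O | intermediate
14 | 3-[(4R)-1-hydroxy-4-(3-methylbut-2-enyl)-3,6-dioxo-4-(triethylsilyloxy)cyclohexyl]-7-methoxycoumarin (ring B numbering, both C-1 epimers, formed in the flask) | COc1ccc2cc(C3(O)CC(=O)[C@@](O[Si](CC)(CC)CC)(CC=C(C)C)CC3=O)c(=O)oc2c1 | intermediate
15 | 7-methoxy-3-[(4R)-4-(3-methylbut-2-enyl)-3,6-dioxo-4-(triethylsilyloxy)cyclohex-1-enyl]coumarin | COc1ccc2cc(C3=CC(=O)[C@@](O[Si](CC)(CC)CC)(CC=C(C)C)CC3=O)c(=O)oc2c1 | intermediate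
16 | 7-methoxy-3-[(4R)-4-hydroxy-4-(3-methylbut-2-enyl)-3,6-dioxocyclohex-1-enyl]coumarin | COc1ccc2cc(C3=CC(=O)[C@@](O)(CC=C(C)C)CC3=O)c(=O)oc2c1 | target

## Step count and least certain steps

Total step count: 10. Longest linear sequence: 7 steps (steps 1 to 3 followed by 7 to 10; the branch through steps 4 to 6 is equally long).

**Step 7 (key step).** Three processes are most likely to cause trouble:
- Turnover may stall, because triethylsilyl transfer to the copper alkoxide is slower than for smaller silyl groups, and the 1,3-dicarbonyl array of the acylcoumarin and the 1,2-diketone of the product can hold the copper centre.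
- Facial selectivity may erode, because the acyl-substituted enolsilane is a weak nucleophile that may need a higher temperature, and a thioester chelate may be looser than an ester chelate.
- Side reactions may compete: conjugate addition of the enolsilane to coumarin C-4, ene reaction of the prenyl alkene with the activated ketone, and a second aldol on the product.

Fallback: setting out from 6 and 11, the same bond is formed without asymmetric induction, by Lewis-acid catalysis with Cu(OTf)2 in the absence of chiral ligand or with catalytic TESOTf in CH2Cl2 at low temperature. This should give racemic S-ethyl 5-(7-methoxy-2-oxochromen-3-yl)-2-(3-methylbut-2-enyl)-4,5-dioxo-2-(triethylsilyloxy)pentanethioate F1. The enantiomers of F1 are separated by preparative chromatography on a chiral stationary phase, and the (R) enantiomer rejoins the route as 12.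

**Step 9.** Enolisation at C-5 of 13 or of 15 may compete, with loss of silanol, which in the ring leads irreversibly towards the benzoquinone. Enolisation of the hindered C-3 methyl ketone may be sluggish, and the amine may condense with the 1,2-diketone.

Fallback: setting out from 12 and returning at 16, the C-6 ketone is taken out of play before ring closure.
- HF·pyridine removes the silyl group to give S-ethyl (2R)-2-hydroxy-5-(7-methoxy-2-oxochromen-3-yl)-2-(3-methylbut-2-enyl)-4,5-dioxopentanethioate F2.
- Hydroxyl-directed reduction with Me4NBH(OAc)3 in MeCN/AcOH delivers hydride to the β-ketone C-6 only, giving S-ethyl (2R)-2,4-dihydroxy-5-(7-methoxy-2-oxochromen-3-yl)-2-(3-methylbut-2-enyl)-5-oxopentanethioate F3.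
- TESOTf and 2,6-lutidine silylate both hydroxyls to give S-ethyl (2R)-5-(7-methoxy-2-oxochromen-3-yl)-2-(3-methylbut-2-enyl)-5-oxo-2,4-bis(triethylsilyloxy)pentanethioate F4.
- Fukuyama coupling as in step 8 gives (4R)-1-(7-methoxy-2-oxochromen-3-yl)-4-(3-methylbut-2-enyl)-2,4-bis(triethylsilyloxy)hexane-1,5-dione F5.
- Aldol condensation (pyrrolidine, AcOH, warm toluene) can now close only the six-membered ring and has no leaving group β to an enolisable position, giving 7-methoxy-3-[(4R)-4-(3-methylbut-2-enyl)-3-oxo-4,6-bis(triethylsilyloxy)cyclohex-1-enyl]coumarin F6.
- HF·pyridine gives 3-[(4R)-4,6-dihydroxy-4-(3-methylbut-2-enyl)-3-oxocyclohex-1-enyl]-7-methoxycoumarin F7, and MnO2 or Dess–Martin periodinane oxidises the allylic secondary alcohol at C-6, leaving the tertiary one, to give 16.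

**Step 8.** Oxidative addition and transmetalation may be slow at the fully substituted thioester, and methyl transfer to the zinc-activated 1,2-diketone may compete.

Fallback: setting out from 12 and returning at 13, the thioester is first reduced (Et3SiH, Pd/C, acetone; Fukuyama reduction) to (2R)-5-(7-methoxy-2-oxochromen-3-yl)-2-(3-methylbut-2-enyl)-4,5-dioxo-2-(triethylsilyloxy)pentanal F8. Aldehyde-selective methyl transfer with MeTi(OiPr)3 at low temperature gives (4R)-5-hydroxy-1-(7-methoxy-2-oxochromen-3-yl)-4-(3-methylbut-2-enyl)-4-(triethylsilyloxy)hexane-1,2-dione F9, and Dess–Martin oxidation of the secondary alcohol gives 13.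

**Step 6.** Water may hydrolyse the activated α-keto thioester, the β,γ double bond may migrate into conjugation, and the oxidant may attack the alkene.

Fallback: setting out from 9 and returning at 11, the ketone is reached by oxidation instead of unmasking. The lithium enolate of commercial ethyl 2-(tert-butyldimethylsilyloxy)acetate (LiN(iPr)2, THF, −78 °C) is alkylated with 9 to give ethyl 2-(tert-butyldimethylsilyloxy)-5-methylhex-4-enoate F10. AlMe3/EtSH converts it into S-ethyl 2-(tert-butyldimethylsilyloxy)-5-methylhex-4-enethioate F11, and HF·pyridine gives S-ethyl 2-hydroxy-5-methylhex-4-enethioate F12. Anhydrous Dess–Martin oxidation gives 11 without contact with water or base.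

**Step 2.** Oxidation may continue at the newly formed acetyl methyl group, and selenium residues may be carried forward.

Fallback: setting out from 4 and returning at 5, nitrosation of the CH2 group with isoamyl nitrite and HCl gives 3-[2-(hydroxyimino)propanoyl]-7-methoxycoumarin F13. Transoximation with aqueous formaldehyde and HCl releases 5.

## Further compounds

F1 | step 7 | racemic S-ethyl 5-(7-methoxy-2-oxochromen-3-yl)-2-(3-methylbut-2-enyl)-4,5-dioxo-2-(triethylsilyloxy)pentanethioate | CCSC(=O)C(O[Si](CC)(CC)CC)(CC=C(C)C)CC(=O)C(=O)c1cc2ccc(OC)cc2oc1=O
F2 | step 9 | S-ethyl (2R)-2-hydroxy-5-(7-methoxy-2-oxochromen-3-yl)-2-(3-methylbut-2-enyl)-4,5-dioxopentanethioate | CCSC(=O)[C@@](O)(CC=C(C)C)CC(=O)C(=O)c1cc2ccc(OC)cc2oc1=O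
F3 | step 9 | S-ethyl (2R)-2,4-dihydroxy-5-(7-methoxy-2-oxochromen-3-yl)-2-(3-methylbut-2-enyl)-5-oxopentanethioate (chain C-4 mainly anti to the C-2 hydroxyl, left open in the SMILES) | CCSC(=O)[C@@](O)(CC=C(C)C)CC(O)C(=O)c1cc2ccc(OC)cc2oc1=O
F4 | step 9 | S-ethyl (2R)-5-(7-methoxy-2-oxochromen-3-yl)-2-(3-methylbut-2-enyl)-5-oxo-2,4-bis(triethylsilyloxy)pentanethioate | CCSC(=O)[C@@](O[Si](CC)(CC)CC)(CC=C(C)C)CC(O[Si](CC)(CC)CC)C(=O)c1cc2ccc(OC)cc2oc1=O
F5 | step 9 | (4R)-1-(7-methoxy-2-oxochromen-3-yl)-4-(3-methylbut-2-enyl)-2,4-bis(triethylsilyloxy)hexane-1,5-dione | CC(=O)[C@@](O[Si](CC)(CC)CC)(CC=C(C)C)CC(O[Si](CC)(CC)CC)C(=O)c1cc2ccc(OC)cc2oc1=O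
F6 | step 9 | 7-methoxy-3-[(4R)-4-(3-methylbut-2-enyl)-3-oxo-4,6-bis(triethylsilyloxy)cyclohex-1-enyl]coumarin | COc1ccc2cc(C3=CC(=O)[C@@](O[Si](CC)(CC)CC)(CC=C(C)C)CC3O[Si](CC)(CC)CC)c(=O)oc2c1
F7 | step 9 | 3-[(4R)-4,6-dihydroxy-4-(3-methylbut-2-enyl)-3-oxocyclohex-1-enyl]-7-methoxycoumarin | COc1ccc2cc(C3=CC(=O)[C@@](O)(CC=C(C)C)CC3O)c(=O)oc2c1
F8 | step 8 | (2R)-5-(7-methoxy-2-oxochromen-3-yl)-2-(3-methylbut-2-enyl)-4,5-dioxo-2-(triethylsilyloxy)pentanal | O=C[C@@](O[Si](CC)(CC)CC)(CC=C(C)C)CC(=O)C(=O)c1cc2ccc(OC)cc2oc1=O
F9 | step 8 | (4R)-5-hydroxy-1-(7-methoxy-2-oxochromen-3-yl)-4-(3-methylbut-2-enyl)-4-(triethylsilyloxy)hexane-1,2-dione (both C-5 epimers) | CC(O)[C@@](O[Si](CC)(CC)CC)(CC=C(C)C)CC(=O)C(=O)c1cc2ccc(OC)cc2oc1=O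
F10 | step 6 | ethyl 2-(tert-butyldimethylsilyloxy)-5-methylhex-4-enoate (racemic) | CCOC(=O)C(O[Si](C)(C)C(C)(C)C)CC=C(C)C
F11 | step 6 | S-ethyl 2-(tert-butyldimethylsilyloxy)-5-methylhex-4-enethioate (racemic) | CCSC(=O)C(O[Si](C)(C)C(C)(C)C)CC=C(C)C
F12 | step 6 | S-ethyl 2-hydroxy-5-methylhex-4-enethioate (racemic) | CCSC(=O)C(O)CC=C(C)C
F13 | step 2 | 3-[2-(hydroxyimino)propanoyl]-7-methoxycoumarin | CC(=NO)C(=O)c1cc2ccc(OC)cc2oc1=O
A1 | alternative 1 | 3-[3-hydroxy-4-(3-methylbut-2-enyl)-6-oxo-4-(triethylsilyloxy)cyclohex-1-enyl]-7-methoxycoumarin (4R, both C-3 epimers) | COc1ccc2cc(C3=CC(O)[C@@](O[Si](CC)(CC)CC)(CC=C(C)C)CC3=O)c(=O)oc2c1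
A2 | alternative 1 | [(1Z,5R)-5-formyl-2-(7-methoxy-2-oxochromen-3-yl)-8-methyl-3-oxo-5-(triethylsilyloxy)nona-1,7-dien-1-yl] trifluoromethanesulfonate | COc1ccc2cc(/C(=C/OS(=O)(=O)C(F)(F)F)C(=O)C[C@](O[Si](CC)(CC)CC)(CC=C(C)C)C=O)c(=O)oc2c1
A3 | alternative 2 | methyl (3R)-3-hydroxy-3-(hydroxymethyl)-6-methylhept-5-enoate | OC[C@@](O)(CC=C(C)C)CC(=O)OC
A4 | alternative 2 | methyl 2-[(2R)-2-(hydroxymethyl)oxiran-2-yl]acetate | OC[C@@]1(CO1)CC(=O)OC
A5 | alternative 3 | 3-[6-(tert-butyldimethylsilyloxy)-4-hydroxy-4-(3-methylbut-2-enyl)-3-oxocyclohex-1-enyl]-7-methoxycoumarin (4R, C-6 not fixed) | COc1ccc2cc(C3=CC(=O)[C@@](O)(CC=C(C)C)CC3O[Si](C)(C)C(C)(C)C)c(=O)oc2c1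
A6 | alternative 3 | (2Z)-4-(tert-butyldimethylsilyloxy)-3-(7-methoxy-2-oxochromen-3-yl)-9-methyl-6-oxodeca-2,8-dienal (C-4 of the chain not fixed) | COc1ccc2cc(/C(=C/C=O)C(O[Si](C)(C)C(C)(C)C)CC(=O)CC=C(C)C)c(=O)oc2c1
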